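**Retrosynthetic overview**

1. The seven-membered carbocycle (C1, C5, C6, C7, C8, C9, C10) carries oxygen on C5, which lies between C1 (bearing the carbonyl carbon C2) and C6, and oxygen on C9, which lies between C8 and C10. C6–C5–C1 can therefore come from a silyloxyvinyl rhodium carbene (acceptor C2 on C1) and C7=C8–C9=C10 from a 2-silyloxy-1,3-diene. Cyclopropanation/Cope rearrangement (formal (4+3)) then closes the ring at C1–C10 and C6–C7 and sets C6, C7 and C10.
2. After the ring is made, the C6–OH directs a Rubottom oxidation that sets the C1 carbinol, and C1–OH directs reduction of both ring ketones (C5, C9). C9–OH then ties up the C1 ester as a temporary bridged γ-lactone, which a chiral-pool C3–C4–C15 organolithium opens (C2–C3 bond).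
3. The lactone ring comes from palladium-catalysed cyclocarbonylation of C6–OH onto a C7 ethynyl group (C11–C12 and C12–O bonds); C5–O is then esterified with (S)-2-methylbutanoic acid.
4. Ring order: cyclopropane (transient), cycloheptadiene, bridged γ-lactone C2–O–C9 (temporary), α-methylene-γ-butyrolactone.

Key step: step 7

Remark on numbering: atoms are numbered as in the target. C1 is the carbinol carbon bearing the 3-hydroxybutanoyl chain C2–C3–C4(–C15), C5 the acyloxy carbon, C6 the lactone O–CH, C7 the ring-fusion CH, C8 the CH2, C9 the CHOH, C10 the CH(CH3) with methyl C14, and C11–C13 the α-methylene lactone carbons. The α face of the seven-membered ring is the one that bears O6, C11, C14 and O1 in the target; β is the opposite face.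

Remark on the catalyst: the enantiomer of Rh2(PTAD)4 that gives the drawn sense of induction with this new carbene/diene pair is chosen by trial; both enantiomers are equally available.

Remark on tautomers: the γ-hydroxy ketones 22, 23, 24, 26 and 27 may equilibrate with their C2–O–C9 lactol forms; they are drawn in the open form of the target, and a lactol would mask C9–O in steps 14 and 15 to the same effect.

**Route**

Step 1
Reactants: 1 3-(trimethylsilyl)prop-2-ynal; 2 diethyl (2-oxobutyl)phosphonate
Product: 3 (4E)-7-(trimethylsilyl)hept-4-en-6-yn-3-one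
Conditions: LiCl, i-Pr2NEt, MeCN, 0 °C to rt
Reagents that add atoms: none
Why: Horner–Wadsworth–Emmons olefination under mild LiCl/amine (Masamune–Roush) conditions tolerates the base-sensitive ynal and should give the (E)-enone, the geometry following from reversible addition of the stabilised phosphonate anion.

Step 2
Reactants: 3 (4E)-7-(trimethylsilyl)hept-4-en-6-yn-3-one
Product: 4 triethyl{[(2Z,4E)-7-(trimethylsilyl)hepta-2,4-dien-6-yn-3-yl]oxy}silane
Conditions: Et3SiOTf, Et3N, Et2O, −78 to 0 °C
Reagents that add atoms: triethylsilyl trifluoromethanesulfonate, CC[Si](CC)(CC)OS(=O)(=O)C(F)(F)F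
Why: Soft enolisation with silyl triflate/amine can only occur at the ethyl CH2 (C10) and should give the more stable (Z)-silyl enol ether (methyl cis to the silyloxy group), which fixes the C9=C10 geometry that later controls C10.

Step 3
Reactants: 5 methyl 2-hydroxyacetate
Product: 6 methyl 2-[(triethylsilyl)oxy]acetate
Conditions: Et3SiCl, imidazole, CH2Cl2, 0 °C to rt
Reagents that add atoms: chlorotriethylsilane, CC[Si](Cl)(CC)CC
Why: Routine silyl ether formation; the triethylsilyl group is chosen because step 8 removes it under conditions that should spare a tert-butyldimethylsilyl enol ether.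

Step 4
Reactants: 6 methyl 2-[(triethylsilyl)oxy]acetate; 7 methyl acetate
Product: 9 methyl 3-oxo-4-[(triethylsilyl)oxy]butanoate, via lithium enolate of methyl acetate 8 (not isolated)
Conditions: 7 (2.2 equiv), LiN(i-Pr)2 (2.2 equiv), THF, −78 °C; then 6, −78 to −30 °C; AcOH quench
Reagents that add atoms: none
Why: Crossed Claisen condensation of a preformed ester enolate with the glycolate ester, driven by deprotonation of the β-keto ester product by the second equivalent of enolate.

Step 5
Reactants: 9 methyl 3-oxo-4-[(triethylsilyl)oxy]butanoate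
Product: 10 methyl 2-diazo-3-oxo-4-[(triethylsilyl)oxy]butanoate
Conditions: 4-acetamidobenzenesulfonyl azide, Et3N, MeCN, 0 °C to rt
Reagents that add atoms: 4-acetamidobenzenesulfonyl azide, CC(=O)Nc1ccc(cc1)S(=O)(=O)N=[N+]=[N-]
Why: Regitz diazo transfer to the doubly activated methylene of the β-keto ester.

Step 6
Reactants: 10 methyl 2-diazo-3-oxo-4-[(triethylsilyl)oxy]butanoate
Product: 11 methyl (3Z)-3-[(tert-butyldimethylsilyl)oxy]-2-diazo-4-[(triethylsilyl)oxy]but-3-enoate
Conditions: t-BuMe2SiOTf, Et3N, CH2Cl2, 0 °C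
Reagents that add atoms: tert-butyldimethylsilyl trifluoromethanesulfonate, CC(C)(C)[Si](C)(C)OS(=O)(=O)C(F)(F)F
Why: Enol silylation of the α-diazo-β-keto ester at its only enolisable position (C6) gives the siloxyvinyl diazoacetate, and the (Z) geometry (two oxygens cis, OTES trans to the diazo carbon) is expected because the C6 substituent avoids the diazo ester unit.

Step 7
Reactants: 4 triethyl{[(2Z,4E)-7-(trimethylsilyl)hepta-2,4-dien-6-yn-3-yl]oxy}silane; 11 methyl (3Z)-3-[(tert-butyldimethylsilyl)oxy]-2-diazo-4-[(triethylsilyl)oxy]but-3-enoate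
Product: 13 methyl 2-[(tert-butyldimethylsilyl)oxy]-7-methyl-3,6-bis[(triethylsilyl)oxy]-4-[(trimethylsilyl)ethynyl]cyclohepta-1,5-diene-1-carboxylate (3/4/7 all-cis; C6–O/C7–alkynyl/C10–CH3 all α), via cis-divinylcyclopropane 12 (not isolated)
Conditions: Rh2(PTAD)4 (dirhodium tetrakis[(1-adamantyl)(N-phthalimido)acetate], 1 mol %, the antipode that furnishes the drawn product), 4 (1.3 equiv), slow addition of 11, hexanes, −40 °C to rt; then 40 °C
Reagents that add atoms: none
Why: Rh2(PTAD)4 extrudes N2 from 11 to give a donor/acceptor rhodium vinylcarbene whose carbene carbon (C1) adds to the most electron-rich double bond of 4, the C9=C10 silyl enol ether, forming C1–C10 and C1–C9 (cis-divinylcyclopropane 12); 12 then undergoes Cope rearrangement through the boat transition state at or near room temperature, breaking C1–C9 and forming C6–C7. The closest known reaction type is the tandem cyclopropanation/Cope rearrangement (formal (4+3) cycloaddition) of siloxyvinyl diazoacetates with dienes under chiral dirhodium tetracarboxylate catalysis, which is also known for oxygenated dienes. The three-membered ring is closed by (2+1) carbene addition and the seven-membered ring by [3,3]-sigmatropic ring expansion of the cis-1,2-divinylcyclopropane, so no ring is closed by attack on an open chain. C6 and C7 become cis because both vinyl termini carry their substituent in the E position (OTES trans to C1 in 11, the alkynyl group trans to C9 in 4) and the boat transition state turns both outward; C10 keeps the geometry of the (Z) enol ether, which places CH3 trans to the dienyl group on the cyclopropane and therefore cis to the C6 and C7 substituents in 13; the absolute sense comes from the chiral catalyst in the cyclopropanation. The step needs site selectivity for C9=C10 over C7=C8 (C7=C8 is trans-disubstituted and conjugated to the alkyne, a pattern such carbenes do not cyclopropanate), attack at the carbene carbon and not at the vinylogous terminus (the C6 substituent, the C5 silyloxy group and the non-polar solvent favour this), and the cis-divinyl arrangement (the vinyl donor of the carbene ends up syn to the alkene substituent that extends the π system).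

Step 8
Reactants: 13 cycloheptadiene from step 7
Product: 14 methyl 2-[(tert-butyldimethylsilyl)oxy]-3-hydroxy-7-methyl-6-oxo-4-[(trimethylsilyl)ethynyl]cyclohept-1-ene-1-carboxylate (3/4/7 all-cis)
Conditions: AcOH/THF/H2O 3:1:1, 0 °C to rt
Reagents that add atoms: none
Why: Mild aqueous acid hydrolyses the isolated triethylsilyl enol ether (protonation at C8, no new stereocentre) and the secondary triethylsilyl ether, whereas the tert-butyldimethylsilyl enol ether of the β-keto ester is a vinylogous silyl carbonate that resists protonation at C1; the weakly acidic medium should not epimerise C10.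

Step 9
Reactants: 14 hydroxy enol ether from step 8
Product: 16 methyl 1-[(tert-butyldimethylsilyl)oxy]-3-hydroxy-7-methyl-2,6-dioxo-4-[(trimethylsilyl)ethynyl]cycloheptane-1-carboxylate (1-O/3-O/4-C/7-C all-cis), via silyloxy epoxide 15 (not isolated)
Conditions: VO(acac)2 (5 mol %), t-BuOOH (1.5 equiv, decane solution), CH2Cl2, 0 °C to rt
Reagents that add atoms: tert-butyl hydroperoxide, CC(C)(C)OO
Why: Hydroxyl-directed vanadium-catalysed epoxidation delivers oxygen to the C1=C5 enol ether from the face of the allylic C6–OH (α), and the silyloxy epoxide opens with O-to-O silyl migration (Rubottom oxidation), so that C1 carries oxygen on the α face and the ester on the β face.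

Step 10
Reactants: 16 α-silyloxy diketone from step 9
Product: 17 methyl 4-ethynyl-1,3-dihydroxy-7-methyl-2,6-dioxocycloheptane-1-carboxylate (1-OH/3-OH/4-ethynyl/7-methyl all-cis)
Conditions: Bu4NF, AcOH (1:1), THF, 0 °C
Reagents that add atoms: none
Why: Fluoride cleaves the tertiary α-silyloxy ether and the C(sp)–Si bond in one operation, and the acetic acid buffer suppresses retro-aldol and retro-Claisen cleavage of the α-hydroxy-β-keto ester.

Step 11
Reactants: 17 dihydroxy diketone from step 10
Product: 19 4-ethynyl-1,2,3-trihydroxy-9-methyl-7-oxabicyclo[4.2.1]nonan-8-one (bridged lactone C2–O–C9; C1–OH α/C5–OH β/C6–OH α/C7–ethynyl α/C10–CH3 α), via tetraol ester 18 (not isolated)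
Conditions: Me4NBH(OAc)3 (6 equiv), MeCN/AcOH 1:1, −30 to 0 °C; aqueous sodium potassium tartrate work-up; then PPTS (cat.), PhMe, 60 °C
Reagents that add atoms: none
Why: Hydroxyl-directed triacetoxyborohydride reduction (Evans–Saksena type): hydride is delivered intramolecularly from the α-oriented C1 (and C6) alkoxyborohydride to the α face of C5 and C9, which sets both new carbinols β (1,2-anti and 1,3-anti to C1–OH), and the cis-1,3 pair C9–OH/C1–CO2Me then lactonises under acid catalysis, which tells C9–OH apart from C5–OH.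

Step 12
Reactants: 19 bridged lactone from step 11; 20 (2S)-1-chloropropan-2-ol
Product: 22 (3S)-1-[4-ethynyl-1,2,3,6-tetrahydroxy-7-methylcycloheptyl]-3-hydroxybutan-1-one (ring: 1α/3α-OH; 2β/6β-OH; 4α-ethynyl; 7α-methyl), via dilithio reagent 21 (not isolated)
Conditions: 20, n-BuLi (1.0 equiv), THF, −78 °C, then LiC10H8 (lithium naphthalenide, 2.1 equiv), −78 °C; separately 19, LiN(SiMe3)2 (4.0 equiv), THF, −78 °C; combine (3 equiv of 21 per 19), −78 °C; aq NH4Cl
Reagents that add atoms: none
Why: Addition of an organolithium to a γ-lactone stops at the lactol alkoxide and gives the hydroxy ketone on work-up; the β-oxido organolithium (reductive lithiation of the chlorohydrin alkoxide, stable at −78 °C because oxide is a poor leaving group) brings C3, C4 and C15 with the (S)-carbinol from the chiral pool and releases C9–OH.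

Step 13
Reactants: 22 ethynyl pentaol ketone from step 12
Product: 23 (3aS,5R,6S,7S,8S,8aR)-5,7,8-trihydroxy-7-[(3S)-3-hydroxybutanoyl]-6-methyl-3-methylideneoctahydro-2H-cyclohepta[b]furan-2-one
Conditions: PdCl2 (5 mol %), SnCl2 (5 mol %), PPh3 (10 mol %), CO (7 atm), MeCN, 75 °C
Reagents that add atoms: carbon monoxide, [C-]#[O+]
Why: Palladium-catalysed cyclocarbonylation of a homopropargylic alcohol: the alkoxycarbonylpalladium species formed at C6–OH adds syn to the cis-disposed ethynyl group in the 5-exo-dig mode and protonolysis gives the α-methylene-γ-butyrolactone, the cis ring fusion being fixed by C6 and C7 from step 7 and no other hydroxyl being able to close a five-membered ring onto the alkyne.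

Step 14
Reactants: 23 lactone tetraol from step 13
Product: 24 (3aS,5R,6S,7S,8S,8aR)-7,8-dihydroxy-6-methyl-3-methylidene-5-[(triethylsilyl)oxy]-7-{(3S)-3-[(triethylsilyl)oxy]butanoyl}octahydro-2H-cyclohepta[b]furan-2-one
Conditions: Et3SiOTf (2.1 equiv), 2,6-lutidine, CH2Cl2, −78 °C
Reagents that add atoms: triethylsilyl trifluoromethanesulfonate, CC[Si](CC)(CC)OS(=O)(=O)C(F)(F)F
Why: Silylation under steric control: the open-chain C4–OH and the ring C9–OH should react much faster than C5–OH (flanked by the fully substituted C1 and by C6) and the tertiary C1–OH.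

Step 15
Reactants: 24 bis(silyl ether) from step 14; 25 (2S)-2-methylbutanoic acid
Product: 26 (3aS,5R,6S,7S,8S,8aR)-7-hydroxy-6-methyl-3-methylidene-2-oxo-5-[(triethylsilyl)oxy]-7-{(3S)-3-[(triethylsilyl)oxy]butanoyl}octahydro-2H-cyclohepta[b]furan-8-yl (2S)-2-methylbutanoate
Conditions: DCC, DMAP (cat.), CH2Cl2, 0 °C to rt
Reagents that add atoms: none
Why: Steglich esterification of the only remaining secondary hydroxyl; the tertiary C1–OH does not acylate under these conditions and the (S) centre of the acid comes from the chiral pool.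

Step 16
Reactants: 26 silylated ester from step 15
Product: 27 (3aS,5R,6S,7S,8S,8aR)-5,7-dihydroxy-7-[(3S)-3-hydroxybutanoyl]-6-methyl-3-methylidene-2-oxooctahydro-2H-cyclohepta[b]furan-8-yl (2S)-2-methylbutanoate (target)
Conditions: HF·pyridine, pyridine, THF, 0 °C
Reagents that add atoms: none
Why: Buffered HF·pyridine removes both triethylsilyl ethers without touching the esters, the α-methylene lactone or the β-hydroxy ketone.

**Compound list**

1 | 3-(trimethylsilyl)prop-2-ynal | C[Si](C)(C)C#CC=O | starting material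
2 | diethyl (2-oxobutyl)phosphonate | CCC(=O)CP(=O)(OCC)OCC | starting material
3 | (4E)-7-(trimethylsilyl)hept-4-en-6-yn-3-one | CCC(=O)/C=C/C#C[Si](C)(C)C | intermediate
4 | triethyl{[(2Z,4E)-7-(trimethylsilyl)hepta-2,4-dien-6-yn-3-yl]oxy}silane | C/C=C(/C=C/C#C[Si](C)(C)C)\O[Si](CC)(CC)CC | intermediate
5 | methyl 2-hydroxyacetate | COC(=O)CO | starting material
6 | methyl 2-[(triethylsilyl)oxy]acetate | COC(=O)CO[Si](CC)(CC)CC | intermediate
7 | methyl acetate | COC(C)=O | starting material
8 | lithium enolate of methyl acetate (formed in situ) | [Li+].[O-]C(=C)OC | intermediate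
9 | methyl 3-oxo-4-[(triethylsilyl)oxy]butanoate | COC(=O)CC(=O)CO[Si](CC)(CC)CC | intermediate
10 | methyl 2-diazo-3-oxo-4-[(triethylsilyl)oxy]butanoate | COC(=O)C(=[N+]=[N-])C(=O)CO[Si](CC)(CC)CC | intermediate
11 | methyl (3Z)-3-[(tert-butyldimethylsilyl)oxy]-2-diazo-4-[(triethylsilyl)oxy]but-3-enoate | COC(=O)C(=[N+]=[N-])/C(O[Si](C)(C)C(C)(C)C)=C/O[Si](CC)(CC)CC | intermediate
12 | cis-divinylcyclopropane: methyl 1-{(Z)-1-[(tert-butyldimethylsilyl)oxy]-2-[(triethylsilyl)oxy]ethenyl}-3-methyl-2-[(triethylsilyl)oxy]-2-[(E)-4-(trimethylsilyl)but-1-en-3-ynyl]cyclopropane-1-carboxylate (both alkenyl groups cis; methyl, ester and ring OTES on the other face; formed in situ) | C[C@@H]1[C@@](C(=O)OC)(/C(O[Si](C)(C)C(C)(C)C)=C/O[Si](CC)(CC)CC)[C@@]1(O[Si](CC)(CC)CC)/C=C/C#C[Si](C)(C)C | intermediate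
13 | methyl 2-[(tert-butyldimethylsilyl)oxy]-7-methyl-3,6-bis[(triethylsilyl)oxy]-4-[(trimethylsilyl)ethynyl]cyclohepta-1,5-diene-1-carboxylate (3/4/7 all-cis) | COC(=O)C1=C(O[Si](C)(C)C(C)(C)C)[C@H](O[Si](CC)(CC)CC)[C@H](C#C[Si](C)(C)C)C=C(O[Si](CC)(CC)CC)[C@@H]1C | intermediate
14 | methyl 2-[(tert-butyldimethylsilyl)oxy]-3-hydroxy-7-methyl-6-oxo-4-[(trimethylsilyl)ethynyl]cyclohept-1-ene-1-carboxylate (3/4/7 all-cis) | COC(=O)C1=C(O[Si](C)(C)C(C)(C)C)[C@H](O)[C@H](C#C[Si](C)(C)C)CC(=O)[C@@H]1C | intermediate
15 | silyloxy epoxide of 14 (C1–C5 epoxide, oxygen on the α face; formed in situ) | COC(=O)[C@@]12O[C@]1(O[Si](C)(C)C(C)(C)C)[C@H](O)[C@H](C#C[Si](C)(C)C)CC(=O)[C@@H]2C | intermediate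
16 | methyl 1-[(tert-butyldimethylsilyl)oxy]-3-hydroxy-7-methyl-2,6-dioxo-4-[(trimethylsilyl)ethynyl]cycloheptane-1-carboxylate (1-O/3-O/4-C/7-C all-cis) | COC(=O)[C@@]1(O[Si](C)(C)C(C)(C)C)C(=O)[C@H](O)[C@H](C#C[Si](C)(C)C)CC(=O)[C@@H]1C | intermediate
17 | methyl 4-ethynyl-1,3-dihydroxy-7-methyl-2,6-dioxocycloheptane-1-carboxylate (1-OH/3-OH/4-ethynyl/7-methyl all-cis) | COC(=O)[C@@]1(O)C(=O)[C@H](O)[C@H](C#C)CC(=O)[C@@H]1C | intermediate
18 | tetraol ester: methyl 4-ethynyl-1,2,3,6-tetrahydroxy-7-methylcycloheptane-1-carboxylate (1α,3α-OH; 2β,6β-OH; 4α-ethynyl; 7α-methyl; formed in situ) | COC(=O)[C@@]1(O)[C@@H](O)[C@H](O)[C@H](C#C)C[C@@H](O)[C@@H]1C | intermediate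
19 | 4-ethynyl-1,2,3-trihydroxy-9-methyl-7-oxabicyclo[4.2.1]nonan-8-one (bridged lactone C2–O–C9) | O=C1O[C@@H]2C[C@@H](C#C)[C@@H](O)[C@H](O)[C@@]1(O)[C@H]2C | intermediate
20 | (2S)-1-chloropropan-2-ol | ClC[C@H](C)O | starting material
21 | dilithio reagent: lithium (2S)-1-lithiopropan-2-olate (formed in situ) | [Li]C[C@H](C)O[Li] | intermediate
22 | (3S)-1-[4-ethynyl-1,2,3,6-tetrahydroxy-7-methylcycloheptyl]-3-hydroxybutan-1-one (ring: 1α,3α-OH; 2β,6β-OH; 4α-ethynyl; 7α-methyl) | C#C[C@@H]1C[C@@H](O)[C@H](C)[C@@](O)(C(=O)C[C@H](C)O)[C@@H](O)[C@@H]1O | intermediate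
23 | (3aS,5R,6S,7S,8S,8aR)-5,7,8-trihydroxy-7-[(3S)-3-hydroxybutanoyl]-6-methyl-3-methylideneoctahydro-2H-cyclohepta[b]furan-2-one | C=C1C(=O)O[C@@H]2[C@H]1C[C@@H](O)[C@H](C)[C@@](O)(C(=O)C[C@H](C)O)[C@H]2O | intermediate
24 | (3aS,5R,6S,7S,8S,8aR)-7,8-dihydroxy-6-methyl-3-methylidene-5-[(triethylsilyl)oxy]-7-{(3S)-3-[(triethylsilyl)oxy]butanoyl}octahydro-2H-cyclohepta[b]furan-2-one | C=C1C(=O)O[C@@H]2[C@H]1C[C@@H](O[Si](CC)(CC)CC)[C@H](C)[C@@](O)(C(=O)C[C@H](C)O[Si](CC)(CC)CC)[C@H]2O | intermediate
25 | (2S)-2-methylbutanoic acid | CC[C@H](C)C(=O)O | starting material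
26 | (3aS,5R,6S,7S,8S,8aR)-7-hydroxy-6-methyl-3-methylidene-2-oxo-5-[(triethylsilyl)oxy]-7-{(3S)-3-[(triethylsilyl)oxy]butanoyl}octahydro-2H-cyclohepta[b]furan-8-yl (2S)-2-methylbutanoate | C=C1C(=O)O[C@@H]2[C@H]1C[C@@H](O[Si](CC)(CC)CC)[C@H](C)[C@@](O)(C(=O)C[C@H](C)O[Si](CC)(CC)CC)[C@H]2OC(=O)[C@@H](C)CC | intermediate
27 | (3aS,5R,6S,7S,8S,8aR)-5,7-dihydroxy-7-[(3S)-3-hydroxybutanoyl]-6-methyl-3-methylidene-2-oxooctahydro-2H-cyclohepta[b]furan-8-yl (2S)-2-methylbutanoate | C=C1C(=O)O[C@@H]2[C@H]1C[C@@H](O)[C@H](C)[C@@](O)(C(=O)C[C@H](C)O)[C@H]2OC(=O)[C@@H](C)CC | target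

**Step count and risks**

Total step count: 16. Longest linear sequence: 14 steps (5 to 27 through steps 3–16).

The three steps most likely to fail:

1. Step 7. The very electron-rich silyl enol ether may attack the rhodium carbene stepwise through a zwitterion, so that open-chain alkylation, cyclopentene formation and loss of the cyclopropane geometry (and with it the C10 relationship) compete with the concerted cyclopropanation/Cope sequence. Fallback, setting out from 3 and 11 and returning at 14: the less nucleophilic enol acetate is used in place of the silyl enol ether. Enynone 3 is converted (LiN(SiMe3)2, THF/HMPA, −78 °C; Ac2O) into (2Z,4E)-7-(trimethylsilyl)hepta-2,4-dien-6-yn-3-yl acetate F1. With 11 under the conditions of step 7 this should cyclopropanate in a concerted manner to the cis-divinylcyclopropane acetate F2 and rearrange to the cycloheptadienyl acetate F3. Lipase-mediated butanolysis of the enol acetate (Candida antarctica lipase B, n-BuOH, t-BuOMe, rt) should give the C9 ketone F4, and the conditions of step 8 then remove the C6 triethylsilyl ether to give 14.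

2. Step 9. Oxygen may be delivered to the β face, or the epoxidation may not proceed, because the C6–OH can lie close to the plane of the deactivated C1=C5 enol ether and coordinate poorly to vanadium; oxidation of the allylic alcohol is a further drain. Fallback, setting out from 14 and returning at 17: substrate-directed epoxidation is replaced by reagent-controlled enolate hydroxylation. Bu4NF/AcOH converts 14 into the free β-keto ester F5 (drawn as its enol; the alkyne is desilylated at the same time). Its sodium enolate (NaN(SiMe3)2, 2 equiv, THF, −78 °C) is hydroxylated with an enantiopure (camphorsulfonyl)oxaziridine (Davis oxidation), using the antipode of the reagent that attacks the α face, which should give 17 directly.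

3. Step 12. The addition may stay incomplete or the material may decompose, through aggregation and low solubility of the polylithiated lactone, proton transfer to the organolithium, or β-elimination of the reagent on warming. Fallback, setting out from 19 and returning at 22: a sulfone-stabilised nucleophile is used and the sulfonyl group removed afterwards. (2S)-1-(Phenylsulfonyl)propan-2-ol F6, made from (S)-propylene oxide and PhSO2Na, is doubly deprotonated (n-BuLi, 2 equiv, THF, −78 °C) and acylated by 19 (pre-treated with LiN(SiMe3)2) to give the β-keto sulfone F7. Reductive desulfonylation with SmI2 (THF/MeOH, −78 °C) should then give 22.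

Further compounds
F1 | step 7 | (2Z,4E)-7-(trimethylsilyl)hepta-2,4-dien-6-yn-3-yl acetate | C/C=C(/C=C/C#C[Si](C)(C)C)\OC(C)=O
F2 | step 7 | cis-divinylcyclopropane acetate: methyl 2-acetoxy-1-{(Z)-1-[(tert-butyldimethylsilyl)oxy]-2-[(triethylsilyl)oxy]ethenyl}-3-methyl-2-[(E)-4-(trimethylsilyl)but-1-en-3-ynyl]cyclopropane-1-carboxylate | C[C@@H]1[C@@](C(=O)OC)(/C(O[Si](C)(C)C(C)(C)C)=C/O[Si](CC)(CC)CC)[C@@]1(OC(C)=O)/C=C/C#C[Si](C)(C)C
F3 | step 7 | methyl 6-acetoxy-2-[(tert-butyldimethylsilyl)oxy]-7-methyl-3-[(triethylsilyl)oxy]-4-[(trimethylsilyl)ethynyl]cyclohepta-1,5-diene-1-carboxylate (3/4/7 all-cis) | COC(=O)C1=C(O[Si](C)(C)C(C)(C)C)[C@H](O[Si](CC)(CC)CC)[C@H](C#C[Si](C)(C)C)C=C(OC(C)=O)[C@@H]1C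
F4 | step 7 | methyl 2-[(tert-butyldimethylsilyl)oxy]-7-methyl-6-oxo-3-[(triethylsilyl)oxy]-4-[(trimethylsilyl)ethynyl]cyclohept-1-ene-1-carboxylate (3/4/7 all-cis) | COC(=O)C1=C(O[Si](C)(C)C(C)(C)C)[C@H](O[Si](CC)(CC)CC)[C@H](C#C[Si](C)(C)C)CC(=O)[C@@H]1C
F5 | step 9 | methyl 4-ethynyl-2,3-dihydroxy-7-methyl-6-oxocyclohept-1-ene-1-carboxylate (enol form of the β-keto ester; 3/4/7 all-cis) | COC(=O)C1=C(O)[C@H](O)[C@H](C#C)CC(=O)[C@@H]1C
F6 | step 12 | (2S)-1-(phenylsulfonyl)propan-2-ol | C[C@H](O)CS(=O)(=O)c1ccccc1
F7 | step 12 | (3S)-1-[4-ethynyl-1,2,3,6-tetrahydroxy-7-methylcycloheptyl]-3-hydroxy-2-(phenylsulfonyl)butan-1-one (ring as in 22; mixture at C3) | C#C[C@@H]1C[C@@H](O)[C@H](C)[C@@](O)(C(=O)C([C@H](C)O)S(=O)(=O)c2ccccc2)[C@@H](O)[C@@H]1O
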